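The readings come from a simulation with made-up constants, and the scatter is random.

| setting | oak | birch | flask |
|---|---|---|---|
| solid substrate | 1.1 M | 1.7 M | 2.3 M |
| partner | 2.53 M | 2.53 M | 2.53 M |
| remark | run made earlier | run made earlier |  |
| time |  |  | 2.0 h |

| run | time / min | target / % | crystals / % |
|---|---|---|---|
| oak | 12.0 | 70.8 | 9.2 |
| oak | 30.0 | 78.8 | 25.6 |
| oak | 60.0 | 77.9 | 24.7 |
| oak | 90.0 | 78.5 | 24.5 |
| birch | 12.0 | 46.3 | 6.8 |
| birch | 30.0 | 74.3 | 40.0 |
| birch | 60.0 | 75.2 | 39.1 |
| birch | 90.0 | 75.3 | 39.6 |

(scatter of a reading: 0.5 percentage points)

- amounts and yields of target count crystals too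
- given per volume of solution although it is solid: solid substrate, crystals
- the numbers in the tables scatter by 0.5 percentage points (one standard deviation)
- at the start none of the solid substrate is in solution
- dissolved substrate means what is dissolved; the solid is not counted in it

- the target and crystals together standing at 2.0 h, as a percentage of the solid substrate charged
- concentration of dissolved substrate in solution at 2.0 h, in percent of saturation

1. The small oak charge of 1.1 M stands flat from 30.0 min at 78.4% target, crystals counted in; the birch charge of 1.7 M stands flat at 74.9%.

2. We carry the charge penalty: the plateau yield given up for each step of 0.600 M more solid substrate at the same partner, read here as 3.5 percentage points.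

3. To whoever takes over: the flask holds 2.3 M solid substrate with 2.53 M partner, 1.00 step above birch. Our reckoning puts its target, crystals counted in, at 71.5% by 2.0 h, with about 0.885 M partner unused.

4. We read the flat oak and birch plateaus, with partner unused, as substrate used up, so we expect 0% of saturation in the flask. Leave the charge alone.

5. The forecast differs from our reckoning: 55.4% (53.5% to 57.5%) and 100% of saturation (96% to 101%), on the ground “With both solids present, dissolved substrate, dissolved target and partner are all fixed.”

6. The flask gives 70.6% at 0% of saturation.

    solid substrate ⇌ dissolved substrate, rate k1*(cs1 - [dissolved substrate]) while solid is left; crystals form when [dissolved substrate] > cs1 (solubility = 0.330 M, k = 0.00620 s⁻¹)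
    dissolved substrate + partner → target (k = 0.00590 L mol⁻¹ s⁻¹)
    2 dissolved substrate → side product (k = 0.0200 L mol⁻¹ s⁻¹)
    crystals ⇌ target, rate k4*(cs4 - [target]) while solid is left; crystals form when [target] > cs4 (solubility = 0.590 M, k = 0.0130 s⁻¹)

The flask ends 0.90 points below our line at 2.0 h, with 0% solid substrate and 0% dissolved substrate left against 36% of the partner, so solid substrate is its limiting reagent, and 29.4% stands as side product. The neighbouring flask has 1.4 M solid substrate with the same partner, half a step above oak, so the charge penalty gives 76.7%. That neighbouring flask stands at 76.6%.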